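The numbers of this flask belong to no real substance.

Solid substrate still undissolved at the end is target not made, so the reckoning below counts what dissolution can pass in the time.

- Wednesday's: solid substrate 0.80 M; partner 1.20 M; temperature 55 °C; time 20 d
- Friday's: solid substrate 0.80 M; partner 1.20 M; temperature 25 °C; time 20 d

    starting material + partner + released group → target + 2 released group (k1 = 0.011 M⁻² min⁻¹, Ea1 = 69.0 kJ mol⁻¹)
    starting material + partner → target + released group (k2 = 2.8 × 10⁻⁷ M⁻¹ min⁻¹, Ea2 = 81.0 kJ mol⁻¹)
    solid substrate ⇌ starting material, rate k3*(cs3 - [starting material]) while solid is left; crystals form when [starting material] > cs3 (cs3 = 0.28 M, k3 = 1.4 × 10⁻⁴ min⁻¹)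
    partner ⇌ dormant form (K4 = 4.2, k4 = 1.6 × 10⁻⁴ min⁻¹, Ea4 = 98.0 kJ mol⁻¹, ΔH4 = −75.0 kJ mol⁻¹)
    (constants at 25 °C)

- solid, in amounts per volume of the solution: solid substrate
- the list of constants is for 25 °C, to be carried to other temperatures by the activation energies and enthalpies
- at the start none of the solid substrate is in solution
- what has only dissolved of solid substrate counts as not reacted

- the best flask by amount of target, in percent of the solid substrate charged; "all alike" if 1.5 percentage points covers them all (Wednesday's / Friday's / all alike)
- amount of target at the end, in percent of the solid substrate charged, Wednesday's
- amount of target at the end, in percent of the solid substrate charged, Friday's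

Dissolution opens at r, the dissolution coefficient times the solubility, which is 3.92 × 10⁻⁵ M min⁻¹, and starting material standing in solution lowers that rate. Let c be the solid charged. The number of whole charges that r passes in the time, N = r·t/c, is 1.41 in both flasks, since dissolution carries no activation energy.

In Wednesday's, released group should multiply pseudo-first-order with constant g, the warmed autocatalytic constant times the solubility and the free partner. That gives 0.0372 min⁻¹, a doubling in 0.310 h, far shorter than the 14.2 d that r needs for the whole charge. Dissolution should therefore be the rate-limiting step there. With N above 1, this reckoning commits to 100% for Wednesday's.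

Friday's has a second slowing, taken here as partner paced by release from the dormant form at equilibrium. That release opens at 3.69 × 10⁻⁵ M min⁻¹, a factor 0.942 of r. It then decays over x = 1.10 lifetimes of the dormant form, so its mean over the time is a further factor (one minus e^−x)/x = 0.607. N shrinks to 0.807, which puts Friday's at 80.7%.

The forecast, a separate judgement, names Wednesday's as best, with 100% there and 83% for Friday's, where it holds that “most of the partner goes dormant before the autocatalytic take-off”.

The simulation gives 100% for Wednesday's and 71.0% for Friday's, so Wednesday's is best, and Friday's stands 9.8 percentage points below this reckoning's figure. Wednesday's passed 50 percent conversion at 7.29 d, and that share of the charge takes 7.09 d at r. A neighbour of Wednesday's, charged with 1.4 M of solid substrate, has the same r but N = 0.806, below 1, so the count allows 80.6% of that charge through in the time. That neighbour gives 79.4% of target, with 20.3% of its charge still solid.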